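A transfer constant of 0.49 min⁻¹ feeds dissolved partner from the held gas towards a saturation level, csat, of 56 mM, and the flasks below differ in temperature.

the same everywhere: starting material 0.93 M; gas 56 mM (held); time 20 h

| flask | temperature |
|---|---|
| zeta | 90 °C |
| gamma | 105 °C |
| alpha | 75 °C |
| beta | 120 °C |

1. the flask with the highest amount of mono adduct, in percent of the starting material charged ("all alike" if they lie within 1.5 percentage points) (zeta / gamma / alpha / beta / all alike)
2. final mono adduct, as a percentage of the starting material charged, in zeta
3. final mono adduct, as a percentage of the starting material charged, in gamma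
4. final mono adduct, as a percentage of the starting material charged, in alpha
5. final mono adduct, as a percentage of the starting material charged, in beta

- at the start none of partner is dissolved
- constants are those at 90 °C; use the activation energies and enthalpies for any other temperature

    starting material + partner → mono adduct (k1 = 0.021 M⁻¹ min⁻¹, Ea1 = 96.0 kJ mol⁻¹)
    gas ⇌ partner, rate k2*(csat - [partner]) (k2 = 0.49 min⁻¹, csat = 56 mM)
    partner + mono adduct → bis adduct (k3 = 0.0016 M⁻¹ min⁻¹, Ea3 = 85.0 kJ mol⁻¹)
    mono adduct ⇌ isomer of the product (K4 = 0.51, k4 = 4.6 × 10⁻⁴ min⁻¹, Ea4 = 117 kJ mol⁻¹, ΔH4 = −37.0 kJ mol⁻¹)
    (constants at 90 °C)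

My own reckoning starts from the balance of partner, the reagent present in the smaller amount, which gains by transfer and loses to both additions. At the start of gamma the first addition draws partner with a constant of 0.0689 min⁻¹, slower than transfer, so partner stays close below csat and the first addition is pseudo-first-order, with a = 0.00415 min⁻¹ in gamma. Mono adduct and isomer of the product relax into each other in gamma with a half-life of 1.29 h, short against 20 h, so they count as one pool P, of which mono adduct is the share f = 76.1%. The second addition takes partner and mono adduct, so the pool in gamma loses to it with λ = 2.08 × 10⁻⁴ min⁻¹, the pool loss constant: the second-addition constant at that temperature, times csat, times f.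

With P = a/(a−λ)·(e^(−λt) − e^(−at)), the product f·P gives 61.9% mono adduct in gamma. The same treatment of beta, with a = 0.0133 min⁻¹, f = 83.3% and λ = 6.40 × 10⁻⁴ min⁻¹, gives 40.6%, less than gamma. For the cooler flasks the reckoning gives ceilings, the converted share: 30.1% in alpha, below gamma, and 75.6% in zeta, above gamma, which leaves zeta open.

The forecast, a little apart from these figures and holding that “The isomer equilibrium is fast”, names gamma, with 56.5% in zeta, 61.4% in gamma, 27.8% in alpha and 41.6% in beta.

The simulation gives gamma, with 56.5% in zeta, 61.7% in gamma, 27.9% in alpha and 41.9% in beta.

At the end of gamma, mono adduct is made at 0.356 times the rate at which it is used up, and it has come down from 64.5% at 10.0 h. For the gamma flask left until 2.0 d, the same formula with the same λ gives 44.0% mono adduct. That flask holds 44.0% mono adduct, 14.2% isomer of the product and 41.8% bis adduct.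

Its constants are assumed; no experiment stands behind them.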